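**Assumption:** the target SMILES has no stereocentre or other stereogenic element, so the compound is achiral and the route makes it as such. The only stereocentres in the route (in 3, 4, 5, 10, 11, 12) are formed racemic and are erased on aromatization.

**Retrosynthetic overview**
- Cut the depside aryl ester C–O bond: 2,4-dimethoxy-6-pentylbenzoic acid (ring A) plus benzyl 4-hydroxy-2-methoxy-6-propylbenzoate (ring B); the benzyl ester is removed last by hydrogenolysis.
- Each arene comes from a methyl 6-alkyl-2,4-dihydroxybenzoate, made by oxidative aromatization of a 6-alkyl-2-hydroxy-4-oxocyclohexene ester.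
- Each cyclohexene ester comes from an intermolecular Michael addition of dimethyl malonate to an (E)-alk-3-en-2-one, followed in the same pot by intramolecular Claisen ring closure.
- Ring B needs 2-OMe and free 4-OH: protect 4-OH as its methoxymethyl (MOM) ether, methylate 2-OH, swap methyl ester for benzyl ester, remove MOM.
- Order: ring A is built and aromatized first, ring B second, and the two are joined by esterification at the end.

**Route**

Step 1
Reactants: 1 dimethyl malonate; 2 (E)-non-3-en-2-one
Product: 4 methyl 2-hydroxy-4-oxo-6-pentylcyclohex-2-ene-1-carboxylate (racemic), via Michael adduct 3 (not isolated)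
Conditions: NaOMe (1.2 equiv), MeOH, reflux; then aq. HCl, 0 °C
Reagents that add atoms: none
Why: The malonate anion adds 1,4 to the enone (intermolecular Michael addition) and the methyl-ketone enolate then closes onto one ester (intramolecular Claisen/Dieckmann condensation), driven by formation of the stabilized cyclic 1,3-dione enolate; the two new stereocentres are racemic and disappear in step 2.

Step 2
Reactants: 4 methyl 2-hydroxy-4-oxo-6-pentylcyclohex-2-ene-1-carboxylate
Product: 6 methyl 2,4-dihydroxy-6-pentylbenzoate, via bromo enol 5 (not isolated)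
Conditions: Br2 (1.0 equiv), DMF, 0 °C, then 80 °C
Reagents that add atoms: none
Why: Bromination of the enolized 1,3-dione followed by thermal dehydrobromination and tautomerization gives the resorcinol (oxidative aromatization), with exactly one equivalent of Br2 to avoid ring bromination.

Step 3
Reactants: 6 methyl 2,4-dihydroxy-6-pentylbenzoate
Product: 7 methyl 2,4-dimethoxy-6-pentylbenzoate
Conditions: MeI (3 equiv), K2CO3 (3 equiv), DMF, 60 °C
Reagents that add atoms: iodomethane, CI
Why: Williamson ether synthesis; excess MeI and K2CO3 in warm DMF methylate both the free 4-OH and the hydrogen-bonded 2-OH.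

Step 4
Reactants: 7 methyl 2,4-dimethoxy-6-pentylbenzoate
Product: 8 2,4-dimethoxy-6-pentylbenzoic acid
Conditions: KOH (8 equiv), DMSO/H2O 4:1, 100 °C; then cold 2 M HCl
Reagents that add atoms: potassium hydroxide, [K+].[OH-]
Why: Saponification of the di-ortho-substituted ester needs the poorly solvated hydroxide of hot KOH/DMSO; the aryl methyl ethers are inert and cold acidification avoids decarboxylation.

Step 5
Reactants: 1 dimethyl malonate; 9 (E)-hept-3-en-2-one
Product: 11 methyl 2-hydroxy-4-oxo-6-propylcyclohex-2-ene-1-carboxylate (racemic), via Michael adduct 10 (not isolated)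
Conditions: NaOMe (1.2 equiv), MeOH, reflux; then aq. HCl, 0 °C
Reagents that add atoms: none
Why: Same intermolecular Michael addition and intramolecular Claisen ring closure as step 1, on the lower homologue; the racemic stereocentres are removed in step 6.

Step 6
Reactants: 11 methyl 2-hydroxy-4-oxo-6-propylcyclohex-2-ene-1-carboxylate
Product: 13 methyl 2,4-dihydroxy-6-propylbenzoate, via bromo enol 12 (not isolated)
Conditions: Br2 (1.0 equiv), DMF, 0 °C, then 80 °C
Reagents that add atoms: none
Why: Bromination and dehydrobromination aromatize the dione to the resorcinol exactly as in step 2.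

Step 7
Reactants: 13 methyl 2,4-dihydroxy-6-propylbenzoate
Product: 14 methyl 2-hydroxy-4-(methoxymethoxy)-6-propylbenzoate
Conditions: MOMCl (1.05 equiv), K2CO3 (1.5 equiv), acetone, 0 °C to rt
Reagents that add atoms: chloromethyl methyl ether, COCCl
Why: Regioselective Williamson-type O-alkylation; the 4-OH is more acidic and free, whereas the 2-OH is held in a hydrogen bond to the ester carbonyl and stays untouched with one equivalent of electrophile.

Step 8
Reactants: 14 methyl 2-hydroxy-4-(methoxymethoxy)-6-propylbenzoate
Product: 15 methyl 2-methoxy-4-(methoxymethoxy)-6-propylbenzoate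
Conditions: MeI (2 equiv), K2CO3 (2 equiv), DMF, 50 °C
Reagents that add atoms: iodomethane, CI
Why: Williamson ether synthesis on the remaining chelated phenol under more forcing conditions; the MOM acetal is stable to base.

Step 9
Reactants: 15 methyl 2-methoxy-4-(methoxymethoxy)-6-propylbenzoate
Product: 16 2-methoxy-4-(methoxymethoxy)-6-propylbenzoic acid
Conditions: KOH (8 equiv), DMSO/H2O 4:1, 90 °C; then cold 1 M HCl to pH 4
Reagents that add atoms: potassium hydroxide, [K+].[OH-]
Why: Saponification of the hindered ester as in step 4; the MOM ether is base-stable and survives a brief, cold, mildly acidic work-up.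

Step 10
Reactants: 16 2-methoxy-4-(methoxymethoxy)-6-propylbenzoic acid
Product: 17 benzyl 2-methoxy-4-(methoxymethoxy)-6-propylbenzoate
Conditions: BnBr (1.1 equiv), K2CO3 (1.5 equiv), DMF, rt
Reagents that add atoms: benzyl bromide, BrCc1ccccc1
Why: SN2 O-alkylation of the carboxylate forms the ester at the benzylic carbon, so the hindered carbonyl carbon is never attacked.

Step 11
Reactants: 17 benzyl 2-methoxy-4-(methoxymethoxy)-6-propylbenzoate
Product: 18 benzyl 4-hydroxy-2-methoxy-6-propylbenzoate
Conditions: HCl (cat.), MeOH, rt to 40 °C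
Reagents that add atoms: none
Why: Acid-catalysed acetal exchange removes the MOM group as dimethoxymethane, while the di-ortho-substituted benzyl ester resists transesterification and the methyl ether is inert.

Step 12
Reactants: 8 2,4-dimethoxy-6-pentylbenzoic acid; 18 benzyl 4-hydroxy-2-methoxy-6-propylbenzoate
Product: 20 benzyl 4-[(2,4-dimethoxy-6-pentylbenzoyl)oxy]-2-methoxy-6-propylbenzoate, via mixed anhydride 19 (not isolated)
Conditions: (CF3CO)2O (4 equiv), toluene, rt
Reagents that add atoms: none
Why: Mixed-anhydride esterification; the electron-rich hindered acid gives a trifluoroacetic mixed anhydride with acylium character that acylates the only free phenol despite the two ortho substituents.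

Step 13
Reactants: 20 benzyl 4-[(2,4-dimethoxy-6-pentylbenzoyl)oxy]-2-methoxy-6-propylbenzoate
Product: 21 4-[(2,4-dimethoxy-6-pentylbenzoyl)oxy]-2-methoxy-6-propylbenzoic acid
Conditions: H2 (1 atm), 10% Pd/C, EtOAc, rt
Reagents that add atoms: none
Why: Catalytic hydrogenolysis cleaves only the benzylic C–O bond of the benzyl ester; the aryl ester and the methyl ethers are stable under neutral conditions.

**Compound list**
1 | dimethyl malonate | COC(=O)CC(=O)OC | starting material
2 | (E)-non-3-en-2-one | CCCCC/C=C/C(C)=O | starting material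
3 | dimethyl 2-(2-oxononan-4-yl)propanedioate (racemic, not isolated) | CCCCCC(CC(C)=O)C(C(=O)OC)C(=O)OC | intermediate
4 | methyl 2-hydroxy-4-oxo-6-pentylcyclohex-2-ene-1-carboxylate (racemic, mainly trans) | CCCCCC1CC(=O)C=C(O)C1C(=O)OC | intermediate
5 | methyl 3-bromo-2-hydroxy-4-oxo-6-pentylcyclohex-2-ene-1-carboxylate (racemic, not isolated) | CCCCCC1CC(=O)C(Br)=C(O)C1C(=O)OC | intermediate
6 | methyl 2,4-dihydroxy-6-pentylbenzoate | CCCCCc1cc(O)cc(O)c1C(=O)OC | intermediate
7 | methyl 2,4-dimethoxy-6-pentylbenzoate | CCCCCc1cc(OC)cc(OC)c1C(=O)OC | intermediate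
8 | 2,4-dimethoxy-6-pentylbenzoic acid | CCCCCc1cc(OC)cc(OC)c1C(=O)O | intermediate
9 | (E)-hept-3-en-2-one | CCC/C=C/C(C)=O | starting material
10 | dimethyl 2-(2-oxoheptan-4-yl)propanedioate (racemic, not isolated) | CCCC(CC(C)=O)C(C(=O)OC)C(=O)OC | intermediate
11 | methyl 2-hydroxy-4-oxo-6-propylcyclohex-2-ene-1-carboxylate (racemic, mainly trans) | CCCC1CC(=O)C=C(O)C1C(=O)OC | intermediate
12 | methyl 3-bromo-2-hydroxy-4-oxo-6-propylcyclohex-2-ene-1-carboxylate (racemic, not isolated) | CCCC1CC(=O)C(Br)=C(O)C1C(=O)OC | intermediate
13 | methyl 2,4-dihydroxy-6-propylbenzoate | CCCc1cc(O)cc(O)c1C(=O)OC | intermediate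
14 | methyl 2-hydroxy-4-(methoxymethoxy)-6-propylbenzoate | CCCc1cc(OCOC)cc(O)c1C(=O)OC | intermediate
15 | methyl 2-methoxy-4-(methoxymethoxy)-6-propylbenzoate | CCCc1cc(OCOC)cc(OC)c1C(=O)OC | intermediate
16 | 2-methoxy-4-(methoxymethoxy)-6-propylbenzoic acid | CCCc1cc(OCOC)cc(OC)c1C(=O)O | intermediate
17 | benzyl 2-methoxy-4-(methoxymethoxy)-6-propylbenzoate | CCCc1cc(OCOC)cc(OC)c1C(=O)OCc1ccccc1 | intermediate
18 | benzyl 4-hydroxy-2-methoxy-6-propylbenzoate | CCCc1cc(O)cc(OC)c1C(=O)OCc1ccccc1 | intermediate
19 | 2,4-dimethoxy-6-pentylbenzoic trifluoroacetic anhydride (not isolated) | CCCCCc1cc(OC)cc(OC)c1C(=O)OC(=O)C(F)(F)F | intermediate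
20 | benzyl 4-[(2,4-dimethoxy-6-pentylbenzoyl)oxy]-2-methoxy-6-propylbenzoate | CCCCCc1cc(OC)cc(OC)c1C(=O)Oc1cc(CCC)c(C(=O)OCc2ccccc2)c(OC)c1 | intermediate
21 | 4-[(2,4-dimethoxy-6-pentylbenzoyl)oxy]-2-methoxy-6-propylbenzoic acid (achiral) | CCCCCc1cc(OC)cc(OC)c1C(=O)Oc1cc(CCC)c(C(=O)O)c(OC)c1 | target

**Step count and risks**

Total step count: 13. Longest linear sequence: 9 steps (steps 5 to 13, from dimethyl malonate and (E)-hept-3-en-2-one). The ring A branch (steps 1 to 4) joins at step 12.

Three steps most likely to fail:

1. Step 2 (Br2/DMF aromatization). The risk is over-bromination of the very electron-rich resorcinol ring, giving mixtures. The fallback sets out from 4 and comes back at 6. It over-brominates on purpose and then cleans up reductively. Compound 4 is treated with Br2 (3.1 equiv) in AcOH at rt, which aromatizes and brominates both free ring positions to give methyl 3,5-dibromo-2,4-dihydroxy-6-pentylbenzoate F1 as a single crystalline product. Hydrogenolysis of both C–Br bonds (H2, 10% Pd/C, NaOAc, MeOH, rt) then gives 6.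

2. Step 9 (saponification of the di-ortho-substituted ester in the presence of the MOM ether). The risk is incomplete hydrolysis, or MOM loss and decarboxylation during acidification. The fallback sets out from 15 and comes back at 16. It avoids attack of hydroxide at the hindered carbonyl by going through the oxidation levels of the benzylic carbon. LiAlH4 in THF at 0 °C reduces 15 to [2-methoxy-4-(methoxymethoxy)-6-propylphenyl]methanol F2. MnO2 in CH2Cl2 at rt oxidizes this to 2-methoxy-4-(methoxymethoxy)-6-propylbenzaldehyde F3. Pinnick oxidation (NaClO2, NaH2PO4, 2-methyl-2-butene, t-BuOH/H2O, rt) then gives 16 under nearly neutral conditions.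

3. Step 12 (depside esterification of a hindered acid with a deactivated phenol). The risk is competing trifluoroacetylation of the phenol or C-acylation of ring B. The fallback sets out from 8 and comes back at 20. It uses an isolated acyl chloride and a preformed phenoxide in place of the acidic mixed-anhydride medium. Compound 8 with oxalyl chloride and catalytic DMF in CH2Cl2 (0 °C to rt) gives 2,4-dimethoxy-6-pentylbenzoyl chloride F4, which is freed of volatiles. Compound 18 is deprotonated with NaH in THF at 0 °C and F4 is added; O-acylation of the sodium phenoxide at rt gives 20.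

**Further compounds**
F1 | step 2 | methyl 3,5-dibromo-2,4-dihydroxy-6-pentylbenzoate | CCCCCc1c(Br)c(O)c(Br)c(O)c1C(=O)OC
F2 | step 9 | [2-methoxy-4-(methoxymethoxy)-6-propylphenyl]methanol | CCCc1cc(OCOC)cc(OC)c1CO
F3 | step 9 | 2-methoxy-4-(methoxymethoxy)-6-propylbenzaldehyde | CCCc1cc(OCOC)cc(OC)c1C=O
F4 | step 12 | 2,4-dimethoxy-6-pentylbenzoyl chloride | CCCCCc1cc(OC)cc(OC)c1C(Cl)=O
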